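Ring A (C1, C10–C14) is disconnected at C1–C10. The target carries C14–O beside quaternary C1 and the exocyclic C11=C20 methylene beside C10, which is the footprint of an epoxide-opening cation–olefin cyclization ended by an allylsilane. One Lewis-acid step on a cis-2,3-epoxy silyl ether tethered to a 2-(silylmethyl)allyl pivalate forms C1–C10, closes ring A and sets C1 and C10 from the single epoxidation-derived centre C14. Ring A is then grown outward: C2 by chelation-controlled alkynylation, C7–C8/C17–C19 from an (S)-malate-derived dioxolanone, and the ten-membered ring by intramolecular Sonogashira coupling and semihydrogenation.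

Key step: step 11

Remarks (one line each):
- Locants C1–C20 are those of the target (briarane numbering) and are used for all intermediates.
- C11 and C14 are separated by exactly two CH2 groups, so the C11–C14 unit enters as methyl 4,4-dimethoxybutanoate; a three-carbon bromoacetal on an acetoacetate dianion would give the homologue and a seven-membered ring.
- By CIP the allylsilane alkene of 14 is E (CH2Si outranks CH2C), although the carbon chain C9–C10=C11–C12 is cis, which is the geometry required.
- The (Z)-allylic alcohol 10 needs D-(−)-tartrate to give the C1 R, C14 S epoxide.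
- C9 is kept as a tert-butyl ester until the epoxide is in place, so no hydride reduction runs beside the pivalate and no acid or fluoride meets the electron-rich silylmethyl allyl pivalate.
- C9 emerges from the aldol (step 21) as a mixture of epimers and is fixed later by oxidation and reduction (steps 26 and 27).

Step 1
Reactants: 1 tert-butyl acetate; 2 methyl 4,4-dimethoxybutanoate
Product: 3 tert-butyl 6,6-dimethoxy-3-oxohexanoate
Conditions: LDA (2.2 equiv), 1 (2.2 equiv), THF, −78 °C; then 2, −78 → −20 °C; aq. NH4Cl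
Reagents that add atoms: none
Why: Crossed Claisen condensation, in which the excess lithium enolate of the tert-butyl ester acylates on the methyl ester and the product is stored as its enolate until quench.

Step 2
Reactants: 3 tert-butyl 6,6-dimethoxy-3-oxohexanoate
Product: 4 tert-butyl (2E)-3-[(diethoxyphosphoryl)oxy]-6,6-dimethoxyhex-2-enoate
Conditions: (EtO)2P(O)Cl, Et3N, DMAP (cat.), DMPU, 0 °C → rt
Reagents that add atoms: diethyl chlorophosphate, CCOP(Cl)(=O)OCC
Why: O-phosphorylation of the β-keto ester under non-chelating amine conditions should give the E enol phosphate (phosphate trans to the ester), the geometry that later places the chain cis to C9.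

Step 3
Reactants: 4 tert-butyl (2E)-3-[(diethoxyphosphoryl)oxy]-6,6-dimethoxyhex-2-enoate; 5 (trimethylsilyl)methylmagnesium chloride
Product: 6 tert-butyl (2E)-6,6-dimethoxy-3-[(trimethylsilyl)methyl]hex-2-enoate
Conditions: 5 (2 equiv), Ni(acac)2 (5 mol%), THF, 0 °C → rt
Reagents that add atoms: none
Why: Nickel-catalysed Kumada-type coupling of the enol phosphate C–O bond proceeds with retention of alkene geometry and should deliver the silylmethyl enoate as a single isomer.

Step 4
Reactants: 6 tert-butyl (2E)-6,6-dimethoxy-3-[(trimethylsilyl)methyl]hex-2-enoate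
Product: 7 tert-butyl (2E)-6-oxo-3-[(trimethylsilyl)methyl]hex-2-enoate
Conditions: PPTS (cat.), acetone/H2O (9:1), 40 °C
Reagents that add atoms: water, O
Why: Mild acid hydrolysis of a dimethyl acetal, tolerated because the allylsilane is deactivated by conjugation with the ester, so protodesilylation and closure onto the oxocarbenium ion are disfavoured.

Step 5
Reactants: 7 tert-butyl (2E)-6-oxo-3-[(trimethylsilyl)methyl]hex-2-enoate; 8 ethyl 2-[bis(2,2,2-trifluoroethoxy)phosphoryl]propanoate
Product: 9 1-tert-butyl 8-ethyl (2E,6Z)-7-methyl-3-[(trimethylsilyl)methyl]octa-2,6-dienedioate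
Conditions: 8, KHMDS, 18-crown-6, THF, −78 °C; then 7
Reagents that add atoms: none
Why: Still–Gennari olefination, whose kinetically controlled elimination should give the (Z)-2-methyl enoate that places C2 cis to C13.

Step 6
Reactants: 9 1-tert-butyl 8-ethyl (2E,6Z)-7-methyl-3-[(trimethylsilyl)methyl]octa-2,6-dienedioate
Product: 10 tert-butyl (2E,6Z)-8-hydroxy-7-methyl-3-[(trimethylsilyl)methyl]octa-2,6-dienoate
Conditions: DIBAL-H (2.2 equiv), CH2Cl2, −78 °C; Rochelle salt
Reagents that add atoms: none
Why: 1,2-Reduction of the ethyl enoate by DIBAL-H at −78 °C, a temperature at which the hindered tert-butyl enoate should not react.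

Step 7
Reactants: 10 tert-butyl (2E,6Z)-8-hydroxy-7-methyl-3-[(trimethylsilyl)methyl]octa-2,6-dienoate
Product: 11 tert-butyl (2E)-5-[(2S,3R)-3-(hydroxymethyl)-3-methyloxiran-2-yl]-3-[(trimethylsilyl)methyl]pent-2-enoate
Conditions: Ti(OiPr)4 (10 mol%), D-(−)-diethyl tartrate (12 mol%), t-BuOOH, 4 Å MS, CH2Cl2, −20 °C
Reagents that add atoms: tert-butyl hydroperoxide, CC(C)(C)OO
Why: Sharpless asymmetric epoxidation, in which the D-(−)-tartrate complex delivers oxygen to the face of the (Z)-2-methyl allylic alcohol that gives C1 R and C14 S, while the electron-poor silylmethyl enoate, not being an allylic alcohol, is left alone.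

Step 8
Reactants: 11 tert-butyl (2E)-5-[(2S,3R)-3-(hydroxymethyl)-3-methyloxiran-2-yl]-3-[(trimethylsilyl)methyl]pent-2-enoate
Product: 12 tert-butyl (2E)-5-[(2S,3R)-3-{[(tert-butyldimethylsilyl)oxy]methyl}-3-methyloxiran-2-yl]-3-[(trimethylsilyl)methyl]pent-2-enoate
Conditions: TBSCl, imidazole, CH2Cl2, 0 °C → rt
Reagents that add atoms: tert-butyldimethylsilyl chloride, CC(C)(C)[Si](C)(C)Cl
Why: Standard silylation of a primary alcohol under conditions that do not open the epoxide.

Step 9
Reactants: 12 tert-butyl (2E)-5-[(2S,3R)-3-{[(tert-butyldimethylsilyl)oxy]methyl}-3-methyloxiran-2-yl]-3-[(trimethylsilyl)methyl]pent-2-enoate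
Product: 13 (2E)-5-[(2S,3R)-3-{[(tert-butyldimethylsilyl)oxy]methyl}-3-methyloxiran-2-yl]-3-[(trimethylsilyl)methyl]pent-2-en-1-ol
Conditions: DIBAL-H (3 equiv), CH2Cl2, −78 → −20 °C; Rochelle salt
Reagents that add atoms: none
Why: DIBAL-H reduction of the tert-butyl enoate to the allylic alcohol at a temperature at which the trisubstituted epoxy silyl ether, lacking a free hydroxyl to direct hydride, should not be opened.

Step 10
Reactants: 13 (2E)-5-[(2S,3R)-3-{[(tert-butyldimethylsilyl)oxy]methyl}-3-methyloxiran-2-yl]-3-[(trimethylsilyl)methyl]pent-2-en-1-ol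
Product: 14 cyclisation precursor, the pivalate of 13
Conditions: PivCl, pyridine, DMAP (cat.), CH2Cl2, 0 °C
Reagents that add atoms: pivaloyl chloride, CC(C)(C)C(Cl)=O
Why: Acylation of the primary allylic alcohol under basic, fluoride-free conditions that avoid 1,4-elimination of the silylmethyl allyl system.

Step 11
Reactants: 14 cyclisation precursor, the pivalate of 13
Product: 15 ring-A alcohol (1S,10S,14S)
Conditions: MeAlCl2 (1.5 equiv), CH2Cl2, −78 °C; aq. NaHCO3
Reagents that add atoms: none
Why: MeAlCl2 binds the epoxide oxygen and the C1–O bond lengthens at the tertiary carbon while C10 of the allylsilane attacks C1 from the rear through a chair with C14–O equatorial; the cation developing at C11 is β to silicon and collapses at once by loss of Me3Si to the C11=C20 methylene. The closest known reaction type is the epoxide-initiated cation–olefin cyclization terminated by an allylsilane (an intramolecular Hosomi–Sakurai-type alkylation). Ring A closes in the 6-endo-trig mode with respect to C10=C11, and the epoxide is opened at its distal carbon C1 (endo opening), so C14 keeps its oxygen on the ring. C1 is set by inversion at the epoxide carbon, whose configuration comes from the tartrate (the cis epoxide places C2 cis to O14), and C10 by the alkene geometry, C9 cis to C12 ending axial and trans to C2. The step needs attack at tertiary C1 rather than 5-exo attack at C14, which the better cation stabilisation at the trisubstituted carbon in a strain-free chair should secure; it also needs the exocyclic alkene only, which silicon secures, and −78 °C should keep the allylic pivalate from ionising.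

Step 12
Reactants: 15 ring-A alcohol (1S,10S,14S)
Product: 16 ring-A C2,C14-diol
Conditions: TBAF, THF, 0 °C → rt
Reagents that add atoms: none
Why: Fluoride cleavage of the only silyl ether in the molecule, with pivalate and alkene inert.

Step 13
Reactants: 16 ring-A C2,C14-diol
Product: 17 ring-A C2 aldehyde with free C14–OH
Conditions: TEMPO (10 mol%), PhI(OAc)2, CH2Cl2, rt
Reagents that add atoms: none
Why: TEMPO/iodine(III) oxidation is selective for the primary alcohol over the secondary C14–OH and gives a non-enolisable aldehyde on quaternary C1.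

Step 14
Reactants: 17 ring-A C2 aldehyde with free C14–OH; 18 trimethylsilylacetylene
Product: 19 propargylic diol (C2 as in the target, 2R by CIP here)
Conditions: 18, EtMgBr, THF, 0 °C; then 17, −40 → 0 °C; aq. NH4Cl
Reagents that add atoms: none
Why: Chelation-controlled (Cram-chelate) Grignard addition, in which the C14 magnesium alkoxide, cis to the formyl group, ties the carbonyl into a six-membered chelate fused to ring A and the acetylide adds from the exposed face anti to C10, which should set C2 with the target configuration.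

Step 15
Reactants: 19 propargylic diol (C2 as in the target, 2R by CIP here)
Product: 20 C2,C14-bis(tert-butyldimethylsilyl) ether of 19
Conditions: TBSOTf (2.5 equiv), 2,6-lutidine, CH2Cl2, 0 °C → rt
Reagents that add atoms: tert-butyldimethylsilyl trifluoromethanesulfonate, CC(C)(C)[Si](C)(C)OS(=O)(=O)C(F)(F)F
Why: Silyl triflate with a hindered base silylates both hindered secondary alcohols without touching the pivalate or the silylalkyne.

Step 16
Reactants: 20 C2,C14-bis(tert-butyldimethylsilyl) ether of 19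
Product: 21 C9 primary alcohol
Conditions: DIBAL-H (2.5 equiv), CH2Cl2, −78 °C; Rochelle salt
Reagents that add atoms: none
Why: Reductive cleavage of the pivalate by DIBAL-H, with silyl ethers and the silylalkyne inert.

Step 17
Reactants: 21 C9 primary alcohol
Product: 22 C9 aldehyde
Conditions: Dess–Martin periodinane, NaHCO3, CH2Cl2, 0 °C
Reagents that add atoms: none
Why: Dess–Martin oxidation under buffered, base-free conditions should spare the epimerisable C10 centre, which is both α to the new carbonyl and allylic.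

Step 18
Reactants: 23 diethyl (S)-malate
Product: 24 diethyl (2S,3R)-2-hydroxy-3-methylbutanedioate
Conditions: LDA (2.1 equiv), THF, −78 → −20 °C; MeI, −78 °C; aq. NH4Cl
Reagents that add atoms: iodomethane, CI
Why: Fráter–Seebach alkylation, in which the chelated alkoxide enolate is methylated anti to the alkoxide, setting the future C17 as R.

Step 19
Reactants: 24 diethyl (2S,3R)-2-hydroxy-3-methylbutanedioate
Product: 25 (2S,3R)-2-hydroxy-3-methylbutanedioic acid
Conditions: KOH, H2O/MeOH, rt; then HCl
Reagents that add atoms: potassium hydroxide, [K+].[OH-]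
Why: Saponification at room temperature, where the carboxylate α-centre should not epimerise.

Step 20
Reactants: 25 (2S,3R)-2-hydroxy-3-methylbutanedioic acid
Product: 26 (2R)-2-[(2S,4S)-2-tert-butyl-5-oxo-1,3-dioxolan-4-yl]propanoic acid
Conditions: t-BuCHO, TsOH (cat.), H2SO4 (cat.), pentane, reflux, water separator; crystallisation
Reagents that add atoms: pivalaldehyde, CC(C)(C)C=O
Why: Acid-catalysed acetalisation of the α-hydroxy acid under equilibrating conditions should favour the cis-2,5-disubstituted dioxolanone, which stores the C8 configuration in the acetal centre (self-regeneration of stereocentres).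

Step 21
Reactants: 22 C9 aldehyde; 26 (2R)-2-[(2S,4S)-2-tert-butyl-5-oxo-1,3-dioxolan-4-yl]propanoic acid
Product: 28 aldol acid with C9–OTES (C9 epimers), via bis-triethylsilyl aldol adduct 27 (not isolated)
Conditions: 26 (1.3 equiv), LiHMDS (2.6 equiv), THF, −78 °C; 22, −78 °C; TESOTf, −78 → −40 °C; pH 5 buffer
Reagents that add atoms: triethylsilyl trifluoromethanesulfonate, CC[Si](CC)(CC)OS(=O)(=O)C(F)(F)F
Why: Aldol addition of a dioxolanone enolate (carboxylate/enolate dianion), which is attacked anti to the tert-butyl group so that C9 replaces H at C8 with retention (C8 S); in-situ silylation blocks retro-aldol and γ-lactonisation onto C19, and the undefined C9 centre is corrected in steps 26–27.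

Step 22
Reactants: 28 aldol acid with C9–OTES (C9 epimers); 29 tert-butyl(diphenyl)(prop-2-yn-1-yloxy)silane
Product: 30 α-hydroxy ynone acid
Conditions: 29 (2.4 equiv), n-BuLi (2.3 equiv), THF, −78 °C; then 28, −78 → −40 °C; aq. NH4Cl
Reagents that add atoms: none
Why: Acylation of a lithium acetylide by a lactone-type carbonyl, in which the tetrahedral adduct of the acylal carbonyl is stable at low temperature (single addition, carboxylate inert) and collapses on work-up with loss of pivalaldehyde to free the tertiary C8–OH.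

Step 23
Reactants: 30 α-hydroxy ynone acid
Product: 31 (Z)-β-iodoenone acid
Conditions: LiI, AcOH, MeCN, rt
Reagents that add atoms: lithium iodide, [Li+].[I-]
Why: Conjugate hydroiodination of the ynone (iodide addition, then protonation of the allenolate) should give the Z iodoenone with iodine on C5 cis to C7, which fixes the later C4/C7 cis relation.

Step 24
Reactants: 31 (Z)-β-iodoenone acid
Product: 33 iodovinyl γ-lactone (7S,8S,17R), via dihydroxy acid 32 (not isolated)
Conditions: Zn(BH4)2, Et2O, −30 °C; aq. NH4Cl; then PPTS (cat.), CH2Cl2, rt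
Reagents that add atoms: none
Why: Chelation-controlled 1,2-reduction, in which zinc bridges the C7 carbonyl and the free C8 hydroxyl and hydride enters from the side of the smaller C17 arm to set C7 as S, after which the γ-hydroxy acid lactonises on O7 because O9 is silylated.

Step 25
Reactants: 33 iodovinyl γ-lactone (7S,8S,17R)
Product: 34 C9 alcohol (C9 epimers)
Conditions: HF·pyridine, pyridine, THF, 0 °C
Reagents that add atoms: none
Why: Buffered HF·pyridine removes the triethylsilyl ether selectively in the presence of TBS, TBDPS and C-silyl groups.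

Step 26
Reactants: 34 C9 alcohol (C9 epimers)
Product: 35 C9 ketone
Conditions: Dess–Martin periodinane, NaHCO3, CH2Cl2, 0 °C
Reagents that add atoms: none
Why: Dess–Martin oxidation converges both C9 epimers on one ketone, while the tertiary C8–OH cannot be oxidised.

Step 27
Reactants: 35 C9 ketone
Product: 36 (9S)-alcohol
Conditions: Zn(BH4)2, Et2O/CH2Cl2, −78 → −40 °C; aq. NH4Cl
Reagents that add atoms: none
Why: Chelation-controlled reduction of the α-hydroxy ketone, in which the lactone presents similar C7–H and C17–H flanks so that the adjacent C10 centre should decide (Felkin–Anh, hydride anti to quaternary C1), giving 9S.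

Step 28
Reactants: 36 (9S)-alcohol
Product: 37 C9 acetate
Conditions: Ac2O, DMAP, pyridine, CH2Cl2, 0 °C → rt
Reagents that add atoms: acetic anhydride, CC(=O)OC(C)=O
Why: DMAP-catalysed acylation of the secondary alcohol installs the final C9 acetate and blocks translactonisation, the tertiary C8–OH being too hindered to react.

Step 29
Reactants: 37 C9 acetate
Product: 39 macrocyclic en-yne, via terminal alkyne 38 (not isolated)
Conditions: TBAF (1.05 equiv), THF, 0 °C; then Pd(PPh3)4 (20 mol%), CuI (40 mol%), Et3N, THF (1 mM), rt, slow addition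
Reagents that add atoms: none
Why: Fluoride unmasks the terminal alkyne and an intramolecular Sonogashira coupling at high dilution joins C4 to C5 with retention of the vinyl iodide geometry, closing the ten-membered ring without creating a stereocentre.

Step 30
Reactants: 39 macrocyclic en-yne
Product: 40 macrocyclic (3Z,5E)-diene
Conditions: H2 (1 atm), Lindlar catalyst, quinoline, EtOAc, rt
Reagents that add atoms: none
Why: Lindlar semihydrogenation delivers H2 syn to give the cis C3=C4 bond, and the poisoned catalyst should spare the diene and the 1,1-disubstituted C11=C20 alkene.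

Step 31
Reactants: 40 macrocyclic (3Z,5E)-diene
Product: 41 C2,C14,C16-triol 9-acetate
Conditions: HF·pyridine, pyridine, THF, 0 °C → rt
Reagents that add atoms: none
Why: Global desilylation under buffered, weakly acidic conditions that should leave the acetate, the lactone and the diene intact.

Step 32
Reactants: 41 C2,C14,C16-triol 9-acetate
Product: 42 target CNP0269068.1
Conditions: Ac2O, pyridine, DMAP (cat.), CH2Cl2, 0 °C → rt
Reagents that add atoms: acetic anhydride, CC(=O)OC(C)=O
Why: Acetylation of the primary and the two secondary alcohols, with the hindered tertiary C8–OH expected to stay free.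

Compound list
1 | tert-butyl acetate | CC(=O)OC(C)(C)C | starting material
2 | methyl 4,4-dimethoxybutanoate | COC(=O)CCC(OC)OC | starting material
3 | tert-butyl 6,6-dimethoxy-3-oxohexanoate | COC(OC)CCC(=O)CC(=O)OC(C)(C)C | intermediate
4 | tert-butyl (2E)-3-[(diethoxyphosphoryl)oxy]-6,6-dimethoxyhex-2-enoate | COC(OC)CC/C(OP(=O)(OCC)OCC)=C\C(=O)OC(C)(C)C | intermediate
5 | (trimethylsilyl)methylmagnesium chloride | C[Si](C)(C)C[Mg]Cl | starting material
6 | tert-butyl (2E)-6,6-dimethoxy-3-[(trimethylsilyl)methyl]hex-2-enoate | COC(OC)CC/C(C[Si](C)(C)C)=C\C(=O)OC(C)(C)C | intermediate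
7 | tert-butyl (2E)-6-oxo-3-[(trimethylsilyl)methyl]hex-2-enoate | O=CCC/C(C[Si](C)(C)C)=C\C(=O)OC(C)(C)C | intermediate
8 | ethyl 2-[bis(2,2,2-trifluoroethoxy)phosphoryl]propanoate | CCOC(=O)C(C)P(=O)(OCC(F)(F)F)OCC(F)(F)F | starting material
9 | 1-tert-butyl 8-ethyl (2E,6Z)-7-methyl-3-[(trimethylsilyl)methyl]octa-2,6-dienedioate | CCOC(=O)/C(C)=C\CC/C(C[Si](C)(C)C)=C\C(=O)OC(C)(C)C | intermediate
10 | tert-butyl (2E,6Z)-8-hydroxy-7-methyl-3-[(trimethylsilyl)methyl]octa-2,6-dienoate | OC/C(C)=C\CC/C(C[Si](C)(C)C)=C\C(=O)OC(C)(C)C | intermediate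
11 | tert-butyl (2E)-5-[(2S,3R)-3-(hydroxymethyl)-3-methyloxiran-2-yl]-3-[(trimethylsilyl)methyl]pent-2-enoate | CC(C)(C)OC(=O)/C=C(C[Si](C)(C)C)\CC[C@@H]1O[C@]1(C)CO | intermediate
12 | tert-butyl (2E)-5-[(2S,3R)-3-{[(tert-butyldimethylsilyl)oxy]methyl}-3-methyloxiran-2-yl]-3-[(trimethylsilyl)methyl]pent-2-enoate | CC(C)(C)OC(=O)/C=C(C[Si](C)(C)C)\CC[C@@H]1O[C@]1(C)CO[Si](C)(C)C(C)(C)C | intermediate
13 | (2E)-5-[(2S,3R)-3-{[(tert-butyldimethylsilyl)oxy]methyl}-3-methyloxiran-2-yl]-3-[(trimethylsilyl)methyl]pent-2-en-1-ol | OC/C=C(C[Si](C)(C)C)\CC[C@@H]1O[C@]1(C)CO[Si](C)(C)C(C)(C)C | intermediate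
14 | cyclisation precursor: pivalate of 13 (C1 R, C14 S cis-epoxide; CIP-E allylsilane with C9 cis to C12) | C[Si](C)(C)C/C(=C/COC(=O)C(C)(C)C)CC[C@@H]1O[C@]1(C)CO[Si](C)(C)C(C)(C)C | intermediate
15 | ring-A alcohol (1S,10S,14S): C14–OH, C1 bearing CH3 and CH2OTBS, C10 bearing CH2OPiv, C11=CH2 | C=C1CC[C@H](O)[C@](C)(CO[Si](C)(C)C(C)(C)C)[C@H]1COC(=O)C(C)(C)C | intermediate
16 | ring-A C2,C14-diol (15 without the silyl group) | C=C1CC[C@H](O)[C@](C)(CO)[C@H]1COC(=O)C(C)(C)C | intermediate
17 | ring-A C2 aldehyde with free C14–OH | C=C1CC[C@H](O)[C@](C)(C=O)[C@H]1COC(=O)C(C)(C)C | intermediate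
18 | trimethylsilylacetylene | C#C[Si](C)(C)C | starting material
19 | propargylic diol: C2 carbinol bearing C3≡C4–SiMe3 (target configuration at C2, 2R by CIP here), C14–OH free | C=C1CC[C@H](O)[C@](C)([C@@H](O)C#C[Si](C)(C)C)[C@H]1COC(=O)C(C)(C)C | intermediate
20 | C2,C14-bis(tert-butyldimethylsilyl) ether of 19 | C=C1CC[C@H](O[Si](C)(C)C(C)(C)C)[C@](C)([C@@H](O[Si](C)(C)C(C)(C)C)C#C[Si](C)(C)C)[C@H]1COC(=O)C(C)(C)C | intermediate
21 | C9 primary alcohol | C=C1CC[C@H](O[Si](C)(C)C(C)(C)C)[C@](C)([C@@H](O[Si](C)(C)C(C)(C)C)C#C[Si](C)(C)C)[C@H]1CO | intermediate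
22 | C9 aldehyde | C=C1CC[C@H](O[Si](C)(C)C(C)(C)C)[C@](C)([C@@H](O[Si](C)(C)C(C)(C)C)C#C[Si](C)(C)C)[C@H]1C=O | intermediate
23 | diethyl (S)-malate | CCOC(=O)[C@@H](O)CC(=O)OCC | starting material
24 | diethyl (2S,3R)-2-hydroxy-3-methylbutanedioate | CCOC(=O)[C@@H](O)[C@@H](C)C(=O)OCC | intermediate
25 | (2S,3R)-2-hydroxy-3-methylbutanedioic acid | OC(=O)[C@@H](O)[C@@H](C)C(O)=O | intermediate
26 | (2R)-2-[(2S,4S)-2-tert-butyl-5-oxo-1,3-dioxolan-4-yl]propanoic acid (cis-dioxolanone) | CC(C)(C)[C@H]1O[C@@H]([C@@H](C)C(O)=O)C(=O)O1 | intermediate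
27 | bis-triethylsilyl aldol adduct (C9–OTES, C19 triethylsilyl ester, dioxolanone intact, C9 epimers) | C=C1CC[C@H](O[Si](C)(C)C(C)(C)C)[C@](C)([C@@H](O[Si](C)(C)C(C)(C)C)C#C[Si](C)(C)C)[C@H]1C(O[Si](CC)(CC)CC)[C@]2(O[C@H](C(C)(C)C)OC2=O)[C@@H](C)C(=O)O[Si](CC)(CC)CC | intermediate
28 | aldol acid: C9 joined to C8 of the dioxolanone (C8 S, C17 R), C9–OTES (epimers), C19 acid | C=C1CC[C@H](O[Si](C)(C)C(C)(C)C)[C@](C)([C@@H](O[Si](C)(C)C(C)(C)C)C#C[Si](C)(C)C)[C@H]1C(O[Si](CC)(CC)CC)[C@]2(O[C@H](C(C)(C)C)OC2=O)[C@@H](C)C(O)=O | intermediate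
29 | tert-butyl(diphenyl)(prop-2-yn-1-yloxy)silane | C#CCO[Si](c1ccccc1)(c1ccccc1)C(C)(C)C | starting material
30 | α-hydroxy ynone acid: C8–OH, C7 ketone, C6≡C5–C16H2OTBDPS | C=C1CC[C@H](O[Si](C)(C)C(C)(C)C)[C@](C)([C@@H](O[Si](C)(C)C(C)(C)C)C#C[Si](C)(C)C)[C@H]1C(O[Si](CC)(CC)CC)[C@@](O)(C(=O)C#CCO[Si](c2ccccc2)(c2ccccc2)C(C)(C)C)[C@@H](C)C(O)=O | intermediate
31 | (Z)-β-iodoenone acid: iodine on C5 cis to C7 | C=C1CC[C@H](O[Si](C)(C)C(C)(C)C)[C@](C)([C@@H](O[Si](C)(C)C(C)(C)C)C#C[Si](C)(C)C)[C@H]1C(O[Si](CC)(CC)CC)[C@@](O)(C(=O)/C=C(\I)CO[Si](c2ccccc2)(c2ccccc2)C(C)(C)C)[C@@H](C)C(O)=O | intermediate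
32 | C7,C8-dihydroxy acid (7S) | C=C1CC[C@H](O[Si](C)(C)C(C)(C)C)[C@](C)([C@@H](O[Si](C)(C)C(C)(C)C)C#C[Si](C)(C)C)[C@H]1C(O[Si](CC)(CC)CC)[C@@](O)([C@@H](O)/C=C(\I)CO[Si](c2ccccc2)(c2ccccc2)C(C)(C)C)[C@@H](C)C(O)=O | intermediate
33 | iodovinyl γ-lactone (7S,8S,17R), C9–OTES (epimers) | C=C1CC[C@H](O[Si](C)(C)C(C)(C)C)[C@](C)([C@@H](O[Si](C)(C)C(C)(C)C)C#C[Si](C)(C)C)[C@H]1C(O[Si](CC)(CC)CC)[C@@]2(O)[C@H](/C=C(\I)CO[Si](c3ccccc3)(c3ccccc3)C(C)(C)C)OC(=O)[C@@H]2C | intermediate
34 | C9 alcohol (epimers) | C=C1CC[C@H](O[Si](C)(C)C(C)(C)C)[C@](C)([C@@H](O[Si](C)(C)C(C)(C)C)C#C[Si](C)(C)C)[C@H]1C(O)[C@@]2(O)[C@H](/C=C(\I)CO[Si](c3ccccc3)(c3ccccc3)C(C)(C)C)OC(=O)[C@@H]2C | intermediate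
35 | C9 ketone | C=C1CC[C@H](O[Si](C)(C)C(C)(C)C)[C@](C)([C@@H](O[Si](C)(C)C(C)(C)C)C#C[Si](C)(C)C)[C@H]1C(=O)[C@@]2(O)[C@H](/C=C(\I)CO[Si](c3ccccc3)(c3ccccc3)C(C)(C)C)OC(=O)[C@@H]2C | intermediate
36 | (9S)-alcohol | C=C1CC[C@H](O[Si](C)(C)C(C)(C)C)[C@](C)([C@@H](O[Si](C)(C)C(C)(C)C)C#C[Si](C)(C)C)[C@H]1[C@H](O)[C@@]2(O)[C@H](/C=C(\I)CO[Si](c3ccccc3)(c3ccccc3)C(C)(C)C)OC(=O)[C@@H]2C | intermediate
37 | C9 acetate (seco compound with silylalkyne and vinyl iodide) | C=C1CC[C@H](O[Si](C)(C)C(C)(C)C)[C@](C)([C@@H](O[Si](C)(C)C(C)(C)C)C#C[Si](C)(C)C)[C@H]1[C@H](OC(C)=O)[C@@]2(O)[C@H](/C=C(\I)CO[Si](c3ccccc3)(c3ccccc3)C(C)(C)C)OC(=O)[C@@H]2C | intermediate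
38 | terminal alkyne from 37 | C=C1CC[C@H](O[Si](C)(C)C(C)(C)C)[C@](C)([C@@H](O[Si](C)(C)C(C)(C)C)C#C)[C@H]1[C@H](OC(C)=O)[C@@]2(O)[C@H](/C=C(\I)CO[Si](c3ccccc3)(c3ccccc3)C(C)(C)C)OC(=O)[C@@H]2C | intermediate
39 | macrocyclic en-yne: ten-membered ring closed at C4–C5, C3≡C4, C5=C6 with C4 cis to C7 | C=C1CC[C@H](O[Si](C)(C)C(C)(C)C)[C@]2(C)[C@@H](O[Si](C)(C)C(C)(C)C)C#C/C(CO[Si](c4ccccc4)(c4ccccc4)C(C)(C)C)=C\[C@@H]3OC(=O)[C@H](C)[C@@]3(O)[C@@H](OC(C)=O)[C@@H]12 | intermediate
40 | macrocyclic (3Z,5E)-diene: C2,C14 TBS ethers, C16 TBDPS ether, C9 acetate | C=C1CC[C@H](O[Si](C)(C)C(C)(C)C)[C@]2(C)[C@@H](O[Si](C)(C)C(C)(C)C)/C=C\C(CO[Si](c4ccccc4)(c4ccccc4)C(C)(C)C)=C/[C@@H]3OC(=O)[C@H](C)[C@@]3(O)[C@@H](OC(C)=O)[C@@H]12 | intermediate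
41 | C2,C14,C16-triol 9-acetate | C=C1CC[C@H](O)[C@]2(C)[C@@H](O)/C=C\C(CO)=C/[C@@H]3OC(=O)[C@H](C)[C@@]3(O)[C@@H](OC(C)=O)[C@@H]12 | intermediate
42 | CNP0269068.1 (1R,2S,7S,8S,9S,10S,14S,17R) | C=C1CC[C@H](OC(C)=O)[C@]2(C)[C@@H](OC(C)=O)/C=C\C(COC(C)=O)=C/[C@@H]3OC(=O)[C@H](C)[C@@]3(O)[C@@H](OC(C)=O)[C@@H]12 | target

Total step count: 32. Longest linear sequence: 29 (steps 1–17 and 21–32); steps 18–20 make dioxolanone 26.

Steps most likely to fail

Step 11. The Lewis acid may ionise the allylic pivalate with 1,4-loss of silicon, which destroys the nucleophile. The ester carbonyl may also capture the C11 cation, or the epoxide may open at C14. The fallback takes the ester out of the cyclisation. It sets out from 13, which is silylated (TESCl, imidazole) to the allylic triethylsilyl ether F1. F1 is cyclised with MeAlCl2 at −78 °C to the ring-A alcohol with C9–OTES F2. PPTS in methanol at 0 °C removes the primary triethylsilyl ether and leaves the neopentyl TBS ether, giving the C9,C14-diol F3. PivCl and pyridine at −20 °C acylate the primary C9–OH in preference to the hindered secondary C14–OH, and the route is rejoined at 15.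

Step 21. The basic dianion may take the doubly activated C10–H instead of adding, with epimerisation at C10 or migration of C11=C20 into conjugation. Bond formation between two congested carbons may also be slow enough for retro-aldol to win before silylation. The fallback uses a base-free Mukaiyama aldol addition. It sets out from 26, which is converted with LiHMDS and TESCl into the bis(triethylsilyl) ketene acetal F4. F4 is combined with 22 under BF3·OEt2 or catalytic TESOTf at −78 °C; attack is again anti to the tert-butyl group and silyl transfer gives the same adduct 27. The usual pH 5 work-up then returns the route to 28.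

Step 29. Strain in the ten-membered en-yne may slow ring closure so far that intermolecular coupling and oxidative alkyne dimerisation take over. Pd(0) may also ionise the allylic C7–O bond of the lactone. The fallback closes the ring as the diene itself. It sets out from 38, isolated after the fluoride treatment. ZrCl4-catalysed anti-hydrostannation with Bu3SnH converts 38 into the (Z)-vinylstannane F5. Intramolecular Stille coupling of F5 (Pd2(dba)3, AsPh3, or copper(I) thiophene-2-carboxylate) joins C4 to C5 and returns the route to 40, so 39 and the semihydrogenation are bypassed.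

Further compounds
F1 | step 11 | allylic triethylsilyl ether of 13 | CC[Si](CC)(CC)OC/C=C(C[Si](C)(C)C)\CC[C@@H]1O[C@]1(C)CO[Si](C)(C)C(C)(C)C
F2 | step 11 | ring-A alcohol with C9–OTES (1S,10S,14S) | C=C1CC[C@H](O)[C@](C)(CO[Si](C)(C)C(C)(C)C)[C@H]1CO[Si](CC)(CC)CC
F3 | step 11 | ring-A C9,C14-diol with C2–OTBS | C=C1CC[C@H](O)[C@](C)(CO[Si](C)(C)C(C)(C)C)[C@H]1CO
F4 | step 21 | bis(triethylsilyl) ketene acetal of 26 | CC[Si](CC)(CC)OC(=O)[C@H](C)C1=C(O[Si](CC)(CC)CC)O[C@@H](C(C)(C)C)O1
F5 | step 29 | (Z)-vinylstannane from 38 | C=C1CC[C@H](O[Si](C)(C)C(C)(C)C)[C@](C)([C@@H](O[Si](C)(C)C(C)(C)C)/C=C\[Sn](CCCC)(CCCC)CCCC)[C@H]1[C@H](OC(C)=O)[C@@]2(O)[C@H](/C=C(\I)CO[Si](c3ccccc3)(c3ccccc3)C(C)(C)C)OC(=O)[C@@H]2C
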